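**Strategy**

Everything rests on disconnecting both aryl–acyl bonds at once. The 2-methylbutanoyl group on C8 of ring A and the isobutyryl group on C8 of ring B differ by a single CH2, so C4 of the first and one methyl carbon of the second are joined through sulfur into one enantiopure diacid. Its bis(acid chloride) acylates the achiral, acyl-free bis-chroman (two 5,7-dihydroxy-2,2-dimethylchromans joined at C6 by the methine, C8 being the only free aromatic carbon of each) twice, closing a temporary 15-membered ring that tells the two enantiotopic rings apart and thereby sets the methine configuration. Nickel then excises the sulfur.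

Key step: step 10

Assumption: the (S)-configured short arm is taken to be the matched control element, meaning that the less strained macrocycle carries the long arm on the ring that gives the (R)-methine of the target; if the opposite holds, the same route is run with the enantiomeric short arm from (R)-3-(acetylsulfanyl)-2-methylpropanoic acid.

Notes on the chemistry
- Ring A is the chroman that ends with the 2-methylbutanoyl group (long arm). Ring B ends with the isobutyryl group (short arm).
- Descriptors change without any change in geometry in two places. The short-arm centre is (S) in 13–16 and 19 but formally (R) in 17 and 18, because COCl outranks CH2S. The methine is (S) in 19 but (R) in 18 and 20, because the sulfur-bearing short arm raises ring B above ring A in 19 only.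
- The pyran oxygen must sit ortho to the blocking ester. A direct annulation of 1 would leave this open, since the chelated ortho-hydroxyls are the less reactive ones. The 4-OH is therefore benzylated first.
- The sulfide is made by S-alkylation with a bromo ester at 0 °C. A hot thiolate opening of the α-methyl lactone would risk epimerisation.

**Route**

Step 1
Reactants: 1 methyl 2,4,6-trihydroxybenzoate
Product: 2 methyl 4-(benzyloxy)-2,6-dihydroxybenzoate
Conditions: BnBr (1.0 equiv), K2CO3 (1.1 equiv), acetone, 25–40 °C
Reagents that add atoms: benzyl bromide, BrCc1ccccc1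
Why: Williamson etherification that is selective for the 4-OH, the most acidic and the only non-chelated phenol (the 2- and 6-OH are hydrogen-bonded to the ester), so that the pyran oxygen of the next step can only be an oxygen ortho to the ester.

Step 2
Reactants: 2 methyl 4-(benzyloxy)-2,6-dihydroxybenzoate; 3 3-methylbut-2-enal
Product: 4 methyl 5-(benzyloxy)-7-hydroxy-2,2-dimethyl-2H-chromene-8-carboxylate
Conditions: 3 (1.3 equiv), ethylenediammonium diacetate (20 mol%), toluene, 110 °C
Reagents that add atoms: none
Why: Amine-catalysed Knoevenagel-type condensation at C3 followed by oxa-6π electrocyclisation (the standard 2H-chromene annulation of resorcinols with enals), in which only the free OH next to the ester can close the pyran because O4 is benzylated, which places the ester at C8 and leaves C6 open.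

Step 3
Reactants: 4 methyl 5-(benzyloxy)-7-hydroxy-2,2-dimethyl-2H-chromene-8-carboxylate
Product: 5 methyl 5,7-dihydroxy-2,2-dimethylchroman-8-carboxylate
Conditions: H2 (1 atm), Pd/C (10 wt% Pd), EtOAc/MeOH, 25 °C
Reagents that add atoms: none
Why: Catalytic hydrogenation saturates the styrene-type C3=C4 bond and hydrogenolyses the benzyl ether in one operation, while the ester, the phenols and the tertiary alkyl aryl ether are inert.

Step 4
Reactants: 5 methyl 5,7-dihydroxy-2,2-dimethylchroman-8-carboxylate; 6 6-methylheptanal
Product: 7 dimethyl 6,6'-(6-methylheptane-1,1-diyl)bis(5,7-dihydroxy-2,2-dimethylchroman-8-carboxylate)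
Conditions: 5 (2.1 equiv), 6 (1.0 equiv), p-TsOH·H2O (10 mol%), CH2Cl2, 0 → 25 °C
Reagents that add atoms: none
Why: Acid-catalysed hydroxyalkylation and Friedel–Crafts alkylation (Baeyer diarylmethane condensation) that can only take place at C6 because the ester blocks C8, and that stops at the bis-adduct because no nucleophilic ring carbon is left; the methine carries two identical rings and is not yet a stereocentre.

Step 5
Reactants: 7 dimethyl 6,6'-(6-methylheptane-1,1-diyl)bis(5,7-dihydroxy-2,2-dimethylchroman-8-carboxylate)
Product: 9 6,6'-(6-methylheptane-1,1-diyl)bis(2,2-dimethylchroman-5,7-diol), via bridged dicarboxylic acid 8 (not isolated)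
Conditions: NaOH (2 M aq, degassed), MeOH, 65 °C, Ar; then HCl to pH 2, 50 °C
Reagents that add atoms: none
Why: Saponification of the salicylate-type esters followed by protodecarboxylation of the phloroglucinol-type acids on acidification (ipso-protonation and loss of CO2), the usual removal of a carboxylate blocking group from a resorcinol nucleus, frees C8 on both rings.

Step 6
Reactants: 10 α-methylene-γ-butyrolactone
Product: 11 (R)-α-methyl-γ-butyrolactone
Conditions: H2 (100 atm), Ru2Cl4((S)-BINAP)2(NEt3) (0.5 mol%), CH2Cl2, 50 °C
Reagents that add atoms: none
Why: Noyori asymmetric hydrogenation in which the exocyclic alkene, held in a chelate with the lactone carbonyl on the chiral Ru–BINAP fragment, takes up hydrogen on one face, the (S)-ligand being expected to give the (R)-lactone (sense and enantiopurity to be confirmed by chiral GC before step 7, the antipodal ligand being the direct remedy).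

Step 7
Reactants: 11 (R)-α-methyl-γ-butyrolactone
Product: 12 ethyl (2R)-4-bromo-2-methylbutanoate
Conditions: HBr (gas), EtOH, 0 → 25 °C
Reagents that add atoms: hydrogen bromide, Br; ethanol, CCO
Why: Acid-mediated lactone opening (bromide displaces the O-alkyl oxygen with Fischer esterification of the acid), a classical lactone-to-ω-bromo-ester conversion that neither touches nor enolises the α-stereocentre.

Step 8
Reactants: 13 (2S)-3-(acetylsulfanyl)-2-methylpropanoic acid; 12 ethyl (2R)-4-bromo-2-methylbutanoate
Product: 16 (2R)-4-{[(2S)-2-carboxypropyl]sulfanyl}-2-methylbutanoic acid, via thiol acid 14 (not isolated), via sulfide monoester 15 (not isolated)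
Conditions: NaOH (aq, degassed), MeOH, 0 °C; then 12, 0 → 25 °C; then NaOH (aq), 25 °C; HCl to pH 2
Reagents that add atoms: sodium hydroxide, [Na+].[OH-]
Why: Thioacetate cleavage, SN2 alkylation of the thiolate by the primary bromide (much faster than ester hydrolysis at 0 °C) and saponification in one flask, in which no bond to either stereocentre is made or broken.

Step 9
Reactants: 16 (2R)-4-{[(2S)-2-carboxypropyl]sulfanyl}-2-methylbutanoic acid
Product: 17 (2R)-4-{[(2R)-3-chloro-2-methyl-3-oxopropyl]sulfanyl}-2-methylbutanoyl chloride
Conditions: (COCl)2 (2.5 equiv), DMF (cat.), CH2Cl2, 0 °C, 1 h; concentrated below 20 °C and used at once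
Reagents that add atoms: oxalyl chloride, ClC(=O)C(=O)Cl
Why: Vilsmeier-type chlorination of both acids under base-free conditions, so that no ketene forms and the α-configurations hold, while the cold and short handling limits attack of the thioether on its own γ-acyl chloride.

Step 10
Reactants: 9 6,6'-(6-methylheptane-1,1-diyl)bis(2,2-dimethylchroman-5,7-diol); 17 (2R)-4-{[(2R)-3-chloro-2-methyl-3-oxopropyl]sulfanyl}-2-methylbutanoyl chloride
Product: 19 sulfur-bridged 15-membered diketone macrocycle (long-arm centre R; short-arm centre S; methine S), via seco keto acid chloride 18 (not isolated)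
Conditions: 9, TiCl4 (6 equiv), CH2Cl2/MeNO2 (10:1), −20 °C; 17 (1.05 equiv) in CH2Cl2 by syringe pump over 12 h (final concentration ≤ 2 mM), −20 → 0 °C; then 25 °C, 12 h; 1 M HCl; diastereomers separated by chromatography
Reagents that add atoms: none
Why: Proposed new method: TiCl4 turns the four phenols of 9 into aryloxytitanium chlorides, one acyl chloride of 17 then acylates C8 of one ring (by direct C-acylation, or by O-acylation at O7 or O5 and Fries migration to C8) to give a seco species such as 18, and the second acyl chloride acylates C8 of the other ring, the closest known reactions being Lewis-acid-promoted ortho-acylation and Fries rearrangement of phloroglucinols and high-dilution Friedel–Crafts macrocyclisation with diacid chlorides. The 15-membered ring closes in this second, intramolecular Friedel–Crafts acylation (aryl C8 to carbonyl carbon, end-to-end macrocyclisation), helped by syringe-pump dilution and by titanium bridging the phenoxides of the two rings into a folded arrangement. Site selectivity is built into 9, because C8 is the only unsubstituted aromatic carbon of each ring and the ketones formed are deactivated towards further acylation. The methine becomes a stereocentre when the two enantiotopic rings receive different arms, and it is controlled by the stereocentres of the tether, chiefly the short-arm centre next to the ring-closing carbonyl, through the unequal strain of the two diastereomeric macrocycles. The selectivity required is that the long arm ends on the ring that makes the methine (S) in 19, and it should be reached under thermodynamic control, since the Lewis acid can reopen and reclose the aryl–methine bond through a tethered o-quinone methide while the hindered, chelated α-branched ketones enolise only slowly. Neither the direction nor the magnitude of this preference is known in advance, so both must be established by experiment, the unwanted diastereomer being recyclable under the same acid.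

Step 11
Reactants: 19 sulfur-bridged 15-membered diketone macrocycle
Product: 20 (2R)-1-{6-[(1R)-1-(5,7-dihydroxy-2,2-dimethyl-8-(2-methylpropanoyl)chroman-6-yl)-6-methylheptyl]-5,7-dihydroxy-2,2-dimethylchroman-8-yl}-2-methylbutan-1-one
Conditions: Raney Ni (W-2 grade, washed to neutrality, deactivated by reflux in acetone), acetone/EtOH, 25 → 50 °C
Reagents that add atoms: none
Why: Raney nickel desulfurisation cleaves both C–S bonds of the dialkyl sulfide at CH2 carbons remote from the retained (R)-centre, which turns the long arm into 2-methylbutanoyl and the short arm into isobutyryl (its centre becomes CH(CH3)2 and is no longer stereogenic), while hydrogen-poor neutral nickel in acetone should spare the chelated aryl ketones and the methine.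

**Compound list**

1 | methyl 2,4,6-trihydroxybenzoate | COC(=O)c1c(O)cc(O)cc1O | starting material
2 | methyl 4-(benzyloxy)-2,6-dihydroxybenzoate | COC(=O)c1c(O)cc(OCc2ccccc2)cc1O | intermediate
3 | 3-methylbut-2-enal | CC(C)=CC=O | starting material
4 | methyl 5-(benzyloxy)-7-hydroxy-2,2-dimethyl-2H-chromene-8-carboxylate | COC(=O)c1c(O)cc(OCc2ccccc2)c2C=CC(C)(C)Oc12 | intermediate
5 | methyl 5,7-dihydroxy-2,2-dimethylchroman-8-carboxylate | COC(=O)c1c(O)cc(O)c2CCC(C)(C)Oc12 | intermediate
6 | 6-methylheptanal | CC(C)CCCCC=O | starting material
7 | dimethyl 6,6'-(6-methylheptane-1,1-diyl)bis(5,7-dihydroxy-2,2-dimethylchroman-8-carboxylate) | CC(C)CCCCC(c1c(O)c(C(=O)OC)c2OC(C)(C)CCc2c1O)c1c(O)c(C(=O)OC)c2OC(C)(C)CCc2c1O | intermediate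
8 | 6,6'-(6-methylheptane-1,1-diyl)bis(5,7-dihydroxy-2,2-dimethylchroman-8-carboxylic acid) | CC(C)CCCCC(c1c(O)c(C(=O)O)c2OC(C)(C)CCc2c1O)c1c(O)c(C(=O)O)c2OC(C)(C)CCc2c1O | intermediate (not isolated)
9 | 6,6'-(6-methylheptane-1,1-diyl)bis(2,2-dimethylchroman-5,7-diol), achiral | CC(C)CCCCC(c1c(O)cc2c(c1O)CCC(C)(C)O2)c1c(O)cc2c(c1O)CCC(C)(C)O2 | intermediate
10 | α-methylene-γ-butyrolactone | C=C1CCOC1=O | starting material
11 | (R)-α-methyl-γ-butyrolactone | C[C@@H]1CCOC1=O | intermediate
12 | ethyl (2R)-4-bromo-2-methylbutanoate | BrCC[C@@H](C)C(=O)OCC | intermediate
13 | (2S)-3-(acetylsulfanyl)-2-methylpropanoic acid | C[C@H](CSC(C)=O)C(=O)O | starting material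
14 | (2S)-2-methyl-3-sulfanylpropanoic acid | C[C@H](CS)C(=O)O | intermediate (not isolated)
15 | (2S)-3-{[(3R)-4-ethoxy-3-methyl-4-oxobutyl]sulfanyl}-2-methylpropanoic acid | C[C@H](CSCC[C@@H](C)C(=O)OCC)C(=O)O | intermediate (not isolated)
16 | (2R)-4-{[(2S)-2-carboxypropyl]sulfanyl}-2-methylbutanoic acid | C[C@H](CSCC[C@@H](C)C(=O)O)C(=O)O | intermediate
17 | (2R)-4-{[(2R)-3-chloro-2-methyl-3-oxopropyl]sulfanyl}-2-methylbutanoyl chloride | C[C@H](CSCC[C@@H](C)C(=O)Cl)C(=O)Cl | intermediate
18 | seco keto acid chloride: long arm on C8 of ring A, free short-arm acyl chloride, ring B unacylated (methine R; long-arm centre R; short-arm centre R by CIP) | ClC(=O)[C@H](C)CSCC[C@@H](C)C(=O)c1c(O)c([C@H](CCCCC(C)C)c2c(O)cc3c(c2O)CCC(C)(C)O3)c(O)c2c1OC(C)(C)CC2 | intermediate (not isolated)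
19 | sulfur-bridged 15-membered diketone macrocycle: C8 of ring A–C(=O)–CH(CH3)–CH2–CH2–S–CH2–CH(CH3)–C(=O)–C8 of ring B (long-arm centre R; short-arm centre S; methine S) | S1CC[C@@H](C)C(=O)c2c(O)c([C@H](CCCCC(C)C)c3c(O)c4c(c(C(=O)[C@H](C)C1)c3O)OC(C)(C)CC4)c(O)c3c2OC(C)(C)CC3 | intermediate
20 | (2R)-1-{6-[(1R)-1-(5,7-dihydroxy-2,2-dimethyl-8-(2-methylpropanoyl)chroman-6-yl)-6-methylheptyl]-5,7-dihydroxy-2,2-dimethylchroman-8-yl}-2-methylbutan-1-one | CC[C@@H](C)C(=O)c1c(O)c([C@H](CCCCC(C)C)c2c(O)c3c(c(C(=O)C(C)C)c2O)OC(C)(C)CC3)c(O)c2c1OC(C)(C)CC2 | target

**Step count**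

Total: 11 steps. Longest linear sequence: 7 steps (steps 1–5, 10 and 11). Steps 6–9 form the convergent branch.

**Steps most likely to fail**

1. Step 10 (Proposed new method). Three processes can defeat it.
   - Intermolecular acylation may outrun ring closure and give oligomers.
   - The two enantiotopic rings may not be told apart, or the wrong one may be preferred.
   - Prolonged Lewis acid may erode the α-centres.

   The fallback uses only known chemistry, sets out from 9 and returns at 20. It abandons the tether and replaces stereocontrol by separation. Compound 9 is mono-acylated at C8 with (2R)-2-methylbutanoyl chloride F1, made from purchased (R)-2-methylbutanoic acid with oxalyl chloride. The conditions are 0.9 equiv of F1, TiCl4, CH2Cl2/MeNO2, −20 → 0 °C, an ordinary Friedel–Crafts acylation of a phloroglucinol-type ring. This should give the mono-ketone F2 as a mixture of both methine configurations, with unreacted 9 recycled. The second ring of F2 is then acylated at its only free carbon with isobutyryl chloride under the same conditions. The product should be 20 together with its methine epimer F3, and the two diastereomers are separated by preparative HPLC.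

2. Step 11. Three processes are of concern.
   - A chelated aryl ketone may be reduced and its carbinol hydrogenolysed through an o-quinone methide.
   - The (R)-centre may epimerise on a basic metal surface.
   - The tetraphenol may bind irreversibly to nickel.

   The fallback sets out from 19 and returns at 20. The four phenols are capped before desulfurisation (Ac2O, pyridine, DMAP, 25 °C) to give the macrocycle tetraacetate F4. Without free ortho-hydroxyls no phenoxide or o-quinone methide can form. Raney Ni as in step 11 should then give the target tetraacetate F5, and K2CO3 in MeOH at 0 °C releases 20.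

3. Step 5. During the slow hydrolysis of the hindered esters, hot alkali may cleave the aryl–methine bond of 7 by retro-Michael loss of a phloroglucinolate, and the electron-rich product may oxidise. The fallback sets out from 5 and returns at 8. It moves the hydrolysis to the monomer, where no bridge exists. Compound 5 is saponified (NaOH, MeOH/H2O, 65 °C, Ar) and acidified cold to pH 3–4 to give 5,7-dihydroxy-2,2-dimethylchroman-8-carboxylic acid F6. Two equivalents of F6 are bridged with 6 under buffered amine catalysis (ethylenediammonium diacetate, THF, 25 °C; Knoevenagel–Michael sequence), with the carboxyl group still blocking C8. This should give 8 directly, which loses CO2 on warming in dilute acid as in the second half of step 5.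

**Further compounds**

F1 | step 10 | (2R)-2-methylbutanoyl chloride | CC[C@@H](C)C(Cl)=O
F2 | step 10 | (2R)-1-{6-[1-(5,7-dihydroxy-2,2-dimethylchroman-6-yl)-6-methylheptyl]-5,7-dihydroxy-2,2-dimethylchroman-8-yl}-2-methylbutan-1-one, both methine configurations | CC[C@@H](C)C(=O)c1c(O)c(C(CCCCC(C)C)c2c(O)cc3c(c2O)CCC(C)(C)O3)c(O)c2c1OC(C)(C)CC2
F3 | step 10 | methine epimer of 20, (2R)-acyl centre with (1S)-methine | CC[C@@H](C)C(=O)c1c(O)c([C@@H](CCCCC(C)C)c2c(O)c3c(c(C(=O)C(C)C)c2O)OC(C)(C)CC3)c(O)c2c1OC(C)(C)CC2
F4 | step 11 | 5,7,5',7'-tetra-O-acetate of macrocycle 19 | S1CC[C@@H](C)C(=O)c2c(OC(C)=O)c([C@H](CCCCC(C)C)c3c(OC(C)=O)c4c(c(C(=O)[C@H](C)C1)c3OC(C)=O)OC(C)(C)CC4)c(OC(C)=O)c3c2OC(C)(C)CC3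
F5 | step 11 | 5,7,5',7'-tetra-O-acetate of 20 | CC[C@@H](C)C(=O)c1c(OC(C)=O)c([C@H](CCCCC(C)C)c2c(OC(C)=O)c3c(c(C(=O)C(C)C)c2OC(C)=O)OC(C)(C)CC3)c(OC(C)=O)c2c1OC(C)(C)CC2
F6 | step 5 | 5,7-dihydroxy-2,2-dimethylchroman-8-carboxylic acid | OC(=O)c1c(O)cc(O)c2CCC(C)(C)Oc12
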